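**Retrosynthetic overview** (side chain numbered C-1' at the benzylic carbon to C-16')
1. Last bond made is the phenol C–O bond at ring C-5, by sterically governed C–H borylation/oxidation of the finished carbon skeleton 24, so no phenol protecting group is carried.
2. 24 comes from oxidation of the C-5' carbinol; the C-12'/C-13' bond comes from addition of an E-alkenyllithium (C-13' to C-16') to a Weinreb amide.
3. The C-7'/C-8' bond comes from a B-alkyl Suzuki coupling of an (R)-2-methylpent-4-enamide (C-11' set by Evans allylation) with a Z-vinyl iodide, which fixes 6'Z.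
4. The C-4'/C-5' bond comes from alpha-selective allylbarium addition to (Z)-3-iodobut-2-enal; the aryl–C-1' bond and the 2'E alkene come from copper-catalysed SN2' opening of isoprene monoxide.
5. No ring is formed; the benzene ring is bought as 2-bromo-6-methylanisole.

Assumption: the carbinol centre made in step 5 (C-5') is carried as a mixture of epimers, because step 11 oxidises it to the ketone.

**Step 1**
Reactants: 1 1-bromo-2-methoxy-3-methylbenzene; 2 2-methyl-2-vinyloxirane (isoprene monoxide)
Product: 4 (E)-4-(2-methoxy-3-methylphenyl)-2-methylbut-2-en-1-ol, via arylmagnesium bromide 3 (not isolated)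
Conditions: Mg, THF, reflux; then CuI (10 mol%), 2, THF, −30 → 0 °C; aq NH4Cl
Reagents that add atoms: none
Why: Copper-catalysed SN2' opening of the vinyl epoxide by the aryl Grignard reagent puts the aryl group on the terminal vinyl carbon and gives the trisubstituted allylic alcohol mainly as the E isomer (about 9:1 expected, minor Z isomer removed by chromatography); no stereocentre is formed.

**Step 2**
Reactants: 4 (E)-4-(2-methoxy-3-methylphenyl)-2-methylbut-2-en-1-ol
Product: 6 1-[(E)-4-chloro-3-methylbut-2-en-1-yl]-2-methoxy-3-methylbenzene, via allylic mesylate 5 (not isolated)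
Conditions: MsCl, 2,4,6-collidine, LiCl, DMF, 0 °C
Reagents that add atoms: lithium chloride, [Li+].[Cl-]
Why: Mesylation followed by in-flask SN2 displacement with chloride (Collington–Meyers allylic chloride synthesis) proceeds without allylic transposition or loss of the E geometry.

**Step 3**
Reactants: 7 but-2-yn-1-ol
Product: 9 (Z)-3-iodobut-2-en-1-ol, via cyclic sodium vinylalanate 8 (not isolated)
Conditions: NaAlH2(OCH2CH2OMe)2, THF, 0 °C → rt; EtOAc; I2, THF, −78 → 0 °C
Reagents that add atoms: iodine, II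
Why: Hydroxyl-directed trans-hydroalumination of the propargylic alcohol followed by iodinolysis of the C–Al bond with retention gives only the 3-iodo Z isomer.

**Step 4**
Reactants: 9 (Z)-3-iodobut-2-en-1-ol
Product: 10 (Z)-3-iodobut-2-enal
Conditions: MnO2 (excess), CH2Cl2, rt, dark; filtered and used at once
Reagents that add atoms: none
Why: Allylic alcohol oxidation with MnO2 is neutral and stops at the aldehyde, leaving the Z vinyl iodide unchanged.

**Step 5**
Reactants: 6 1-[(E)-4-chloro-3-methylbut-2-en-1-yl]-2-methoxy-3-methylbenzene; 10 (Z)-3-iodobut-2-enal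
Product: 12 (2Z,6E)-2-iodo-8-(2-methoxy-3-methylphenyl)-6-methylocta-2,6-dien-4-ol, via allylbarium chloride 11 (not isolated)
Conditions: active Ba [BaI2, LiC12H10 (lithium biphenylide, 2 equiv), THF, rt]; 6, −78 °C; 10, −78 °C; aq NH4Cl
Reagents that add atoms: none
Why: Yamamoto allylbarium 1,2-addition, in which the allylbarium formed at −78 °C reacts at its unsubstituted (alpha) carbon with retention of the E geometry and the aldehyde reacts far faster than the vinyl iodide; the new carbinol centre forms unselectively and is removed in step 11.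

**Step 6**
Reactants: 13 (S)-4-benzyl-3-propionyloxazolidin-2-one; 14 allyl iodide
Product: 16 (S)-4-benzyl-3-[(R)-2-methylpent-4-enoyl]oxazolidin-2-one, via sodium Z-enolate 15 (not isolated)
Conditions: NaN(SiMe3)2, THF, −78 °C; 14, −78 → −40 °C
Reagents that add atoms: none
Why: Evans asymmetric alkylation, in which the chelated sodium Z-enolate is allylated on the face opposite the benzyl group, sets the future C-11' centre as R (dr about 98:2, minor diastereomer removed by chromatography).

**Step 7**
Reactants: 16 (S)-4-benzyl-3-[(R)-2-methylpent-4-enoyl]oxazolidin-2-one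
Product: 17 (R)-N-methoxy-N,2-dimethylpent-4-enamide
Conditions: MeNH(OMe)·HCl, AlMe3, CH2Cl2, −10 → 0 °C
Reagents that add atoms: N,O-dimethylhydroxylamine hydrochloride, CNOC.Cl
Why: Aluminium amide transamination (Weinreb amide synthesis) cleaves the exocyclic imide C–N bond under non-basic conditions, so the alpha centre is not epimerised and the auxiliary is recovered.

**Step 8**
Reactants: 17 (R)-N-methoxy-N,2-dimethylpent-4-enamide; 12 (2Z,6E)-2-iodo-8-(2-methoxy-3-methylphenyl)-6-methylocta-2,6-dien-4-ol
Product: 19 (2R,6Z,10E)-8-hydroxy-N-methoxy-12-(2-methoxy-3-methylphenyl)-N,2,6,10-tetramethyldodeca-6,10-dienamide, via B-alkyl-9-BBN borane 18 (not isolated)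
Conditions: 9-BBN, THF, 0 °C → rt; then 12, PdCl2(dppf) (5 mol%), AsPh3 (10 mol%), Cs2CO3, DMF/H2O, rt
Reagents that add atoms: none
Why: B-alkyl Suzuki–Miyaura coupling, that is anti-Markovnikov hydroboration of the terminal alkene, oxidative addition of the vinyl iodide to zerovalent palladium, transmetalation and reductive elimination with retention, places the new chain cis to the carbinol carbon (the future 6'Z alkene) and leaves the C-2 centre untouched.

**Step 9**
Reactants: 20 2-methylbut-3-yn-2-ol
Product: 21 (E)-2-methyl-4-(tributylstannyl)but-3-en-2-ol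
Conditions: Bu3SnH, AIBN (cat.), neat, 80 °C
Reagents that add atoms: tributyltin hydride, CCCC[SnH](CCCC)CCCC
Why: Radical hydrostannylation of the terminal alkyne puts tin on the terminal carbon and, through reversible stannyl-radical addition, funnels the product to the E isomer.

**Step 10**
Reactants: 21 (E)-2-methyl-4-(tributylstannyl)but-3-en-2-ol; 19 (2R,6Z,10E)-8-hydroxy-N-methoxy-12-(2-methoxy-3-methylphenyl)-N,2,6,10-tetramethyldodeca-6,10-dienamide
Product: 23 (2E,6Z,11R,13E)-5,15-dihydroxy-1-(2-methoxy-3-methylphenyl)-3,7,11,15-tetramethylhexadeca-2,6,13-trien-12-one, via dilithio alkenyl alkoxide 22 (not isolated)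
Conditions: 21 (3 equiv), n-BuLi (6 equiv), THF, −78 → −30 °C; then 19, −78 → −20 °C; aq NH4Cl
Reagents that add atoms: none
Why: Tin–lithium exchange gives the E-alkenyllithium with retention, and its addition to the Weinreb amide stops at the chelated tetrahedral intermediate (Weinreb ketone synthesis), so the E-enone forms on work-up without over-addition or epimerisation at C-11'; one equivalent of 22 is spent on the free carbinol.

**Step 11**
Reactants: 23 (2E,6Z,11R,13E)-5,15-dihydroxy-1-(2-methoxy-3-methylphenyl)-3,7,11,15-tetramethylhexadeca-2,6,13-trien-12-one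
Product: 24 (2E,6Z,11R,13E)-15-hydroxy-1-(2-methoxy-3-methylphenyl)-3,7,11,15-tetramethylhexadeca-2,6,13-triene-5,12-dione
Conditions: Dess–Martin periodinane, NaHCO3, CH2Cl2, 0 °C; Na2S2O3/NaHCO3 work-up
Reagents that add atoms: none
Why: Buffered Dess–Martin oxidation converts the secondary allylic carbinol to the ketone under neutral conditions that leave the tertiary alcohol untouched and neither move the 2',3'-alkene into conjugation nor isomerise the 6'Z-enone.

**Step 12**
Reactants: 24 (2E,6Z,11R,13E)-15-hydroxy-1-(2-methoxy-3-methylphenyl)-3,7,11,15-tetramethylhexadeca-2,6,13-triene-5,12-dione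
Product: 26 (2E,6Z,11R,13E)-15-hydroxy-1-(5-hydroxy-2-methoxy-3-methylphenyl)-3,7,11,15-tetramethylhexadeca-2,6,13-triene-5,12-dione (CNP0243623.1), via C-aryl O-alkyl bis(pinacolboryl) intermediate 25 (not isolated)
Conditions: [Ir(cod)OMe]2 (3 mol%), 3,4,7,8-tetramethyl-1,10-phenanthroline (6 mol%), B2pin2 (1.5 equiv), THF, 50 °C; then 4-MeC6H4NMe2 N-oxide (4 equiv), rt; pH 7 buffer
Reagents that add atoms: N,N-dimethyl-4-toluidine N-oxide, Cc1ccc(cc1)[N+](C)(C)[O-]
Why: Proposed new method: a one-flask undirected iridium-catalysed arene C–H borylation followed by amine N-oxide oxidation, used as the final step on an unprotected substrate that carries a Z-enone, a skipped (beta,gamma) enone, an E-gamma-hydroxyenone and a free tertiary alcohol; the tris(boryl) complex of trivalent iridium cleaves only sp2 C–H bonds with no ortho or cis neighbour, so among all sp2 C–H bonds of 24 only ring C-5–H of the 1,2,3-trisubstituted arene (para to OMe) should react, the carbinol is masked in the flask as its O–Bpin ether by the HBpin released, and the N-oxide then adds to boron and triggers 1,2-migration of the aryl group from B to O (the C–O bond-forming event) without the peroxide or base that would epoxidise or isomerise the enones; the closest known reaction type is the one-pot iridium C–H borylation/peroxymonosulfate oxidation of 1,2,3-trisubstituted arenes to 3,4,5-trisubstituted phenols together with N-oxide ipso-hydroxylation of arylboronates, neither of which has been shown on an enone-rich polyene.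

**Compound list**
1 | 1-bromo-2-methoxy-3-methylbenzene (2-bromo-6-methylanisole) | COc1c(C)cccc1Br | starting material
2 | 2-methyl-2-vinyloxirane (isoprene monoxide, racemic) | C=CC1(C)CO1 | starting material
3 | (2-methoxy-3-methylphenyl)magnesium bromide | COc1c(C)cccc1[Mg]Br | intermediate
4 | (E)-4-(2-methoxy-3-methylphenyl)-2-methylbut-2-en-1-ol | COc1c(C)cccc1C/C=C(\C)CO | intermediate
5 | (E)-4-(2-methoxy-3-methylphenyl)-2-methylbut-2-en-1-yl methanesulfonate | COc1c(C)cccc1C/C=C(\C)COS(C)(=O)=O | intermediate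
6 | 1-[(E)-4-chloro-3-methylbut-2-en-1-yl]-2-methoxy-3-methylbenzene | COc1c(C)cccc1C/C=C(\C)CCl | intermediate
7 | but-2-yn-1-ol | CC#CCO | starting material
8 | sodium 2,2-bis(2-methoxyethoxy)-3-methyl-2,5-dihydro-1,2-oxaaluminol-2-uide (cyclic Z-vinylalanate) | CC1=CCO[Al-]1(OCCOC)OCCOC.[Na+] | intermediate
9 | (Z)-3-iodobut-2-en-1-ol | C/C(I)=C/CO | intermediate
10 | (Z)-3-iodobut-2-enal | C/C(I)=C/C=O | intermediate
11 | [(E)-4-(2-methoxy-3-methylphenyl)-2-methylbut-2-en-1-yl]barium chloride | COc1c(C)cccc1C/C=C(\C)C[Ba]Cl | intermediate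
12 | (2Z,6E)-2-iodo-8-(2-methoxy-3-methylphenyl)-6-methylocta-2,6-dien-4-ol (racemic at C-4) | COc1c(C)cccc1C/C=C(\C)CC(O)/C=C(/C)I | intermediate
13 | (S)-4-benzyl-3-propionyloxazolidin-2-one | CCC(=O)N1[C@@H](Cc2ccccc2)COC1=O | starting material
14 | allyl iodide (3-iodoprop-1-ene) | C=CCI | starting material
15 | sodium (Z)-enolate of 13 | C/C=C(\[O-])N1[C@@H](Cc2ccccc2)COC1=O.[Na+] | intermediate
16 | (S)-4-benzyl-3-[(R)-2-methylpent-4-enoyl]oxazolidin-2-one | C=CC[C@@H](C)C(=O)N1[C@@H](Cc2ccccc2)COC1=O | intermediate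
17 | (R)-N-methoxy-N,2-dimethylpent-4-enamide | C=CC[C@@H](C)C(=O)N(C)OC | intermediate
18 | (R)-5-(9-borabicyclo[3.3.1]nonan-9-yl)-N-methoxy-N,2-dimethylpentanamide | C1CCC2CCCC1B2CCC[C@@H](C)C(=O)N(C)OC | intermediate
19 | (2R,6Z,10E)-8-hydroxy-N-methoxy-12-(2-methoxy-3-methylphenyl)-N,2,6,10-tetramethyldodeca-6,10-dienamide (C-8 epimers) | COc1c(C)cccc1C/C=C(\C)CC(O)/C=C(/C)CCC[C@@H](C)C(=O)N(C)OC | intermediate
20 | 2-methylbut-3-yn-2-ol | CC(C)(O)C#C | starting material
21 | (E)-2-methyl-4-(tributylstannyl)but-3-en-2-ol | CCCC[Sn](CCCC)(CCCC)/C=C/C(C)(C)O | intermediate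
22 | lithium (E)-4-lithio-2-methylbut-3-en-2-olate | [Li]/C=C/C(C)(C)O[Li] | intermediate
23 | (2E,6Z,11R,13E)-5,15-dihydroxy-1-(2-methoxy-3-methylphenyl)-3,7,11,15-tetramethylhexadeca-2,6,13-trien-12-one (C-5 epimers) | COc1c(C)cccc1C/C=C(\C)CC(O)/C=C(/C)CCC[C@@H](C)C(=O)/C=C/C(C)(C)O | intermediate
24 | (2E,6Z,11R,13E)-15-hydroxy-1-(2-methoxy-3-methylphenyl)-3,7,11,15-tetramethylhexadeca-2,6,13-triene-5,12-dione | COc1c(C)cccc1C/C=C(\C)CC(=O)/C=C(/C)CCC[C@@H](C)C(=O)/C=C/C(C)(C)O | intermediate
25 | 24 carrying a pinacolboryl group at ring C-5 and a pinacolboryl ether at the C-15 oxygen | COc1c(C)cc(B2OC(C)(C)C(C)(C)O2)cc1C/C=C(\C)CC(=O)/C=C(/C)CCC[C@@H](C)C(=O)/C=C/C(C)(C)OB1OC(C)(C)C(C)(C)O1 | intermediate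
26 | (2E,6Z,11R,13E)-15-hydroxy-1-(5-hydroxy-2-methoxy-3-methylphenyl)-3,7,11,15-tetramethylhexadeca-2,6,13-triene-5,12-dione (CNP0243623.1) | COc1c(C)cc(O)cc1C/C=C(\C)CC(=O)/C=C(/C)CCC[C@@H](C)C(=O)/C=C/C(C)(C)O | target

**Step count**
Total: 12 steps. Longest linear sequence: 7 steps (1 → 4 → 6 → 12 → 19 → 23 → 24 → 26, that is steps 1, 2, 5, 8, 10, 11 and 12).

**Three steps most likely to fail**

Step 12 (the proposed new step). The iridium boryl/hydride species or HBpin could reduce or borylate one of the enones, or isomerise the 6'Z or the skipped 2',3'-alkene, and the N-oxide stage could be slow on the hindered bis-boryl compound. The fallback uses known chemistry, sets out from 1 and comes back to the route at 26. The phenol oxygen is installed first on the simple bromoarene, where the iridium borylation/oxidation sequence is established, and is carried as a silyl ether.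
- 1 is borylated ([Ir(cod)OMe]2, 4,4'-di-tert-butyl-2,2'-bipyridine, B2pin2) at the only unhindered position to the arylboronate F1.
- F1 is oxidised in the same flask with aqueous KHSO5 (as its triple salt 2KHSO5·KHSO4·K2SO4) to 3-bromo-4-methoxy-5-methylphenol F2, which is silylated (t-BuMe2SiCl, imidazole, DMF) to the aryl silyl ether F3.
- The chemistry of steps 1, 2, 5, 8, 10 and 11 is then repeated unchanged in the silyl ether series. This passes through the arylmagnesium bromide F4, the allylic alcohol F5, its mesylate F6, the allylic chloride F7, the allylbarium chloride F8, the iodo dienol F9 (from F8 and 10), the Weinreb amide F10 (from F9 and 18), the hydroxy enone F11 (from F10 and 22) and the silylated dione F12.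
- Bu4NF buffered with AcOH (THF, 0 °C) removes the silyl group from F12 and gives 26.

Step 5. The organobarium reagent could attack the vinyl iodide, the iodoenal 10 could decompose or lose its Z geometry before it reacts, or the doubly activated benzylic/allylic CH2 of 6 could be metalated. The fallback sets out from 9 and 18 and comes back to the route at 19. It reverses the order of the two unions, so that the organobarium reagent meets only a stable, iodine-free enal.
- Borane 18 is coupled with 9 under the conditions of step 8 to give the Z-allylic alcohol F13.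
- MnO2 oxidises F13 to the neral-type Z-enal F14.
- Allylbarium 11 adds to the aldehyde of F14 at −78 °C (the Weinreb amide is much less electrophilic) to give 19.

Step 10. Tin–lithium exchange on the lithium alkoxide of 21 may be incomplete, and the excess basic reagent may enolise the amide. The fallback sets out from 19 and 20 and comes back to the route at 23.
- 20 is doubly deprotonated with butyllithium (THF, −78 °C) to the dilithio acetylide F15.
- F15 adds to the Weinreb amide of 19 to give the ynone F16.
- CrCl2 in aqueous THF (divalent chromium, two single-electron transfers with protonation) reduces the ynone selectively to the E-enone 23.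

**Further compounds**
F1 | step 12 | 2-(3-bromo-4-methoxy-5-methylphenyl)-4,4,5,5-tetramethyl-1,3,2-dioxaborolane | COc1c(C)cc(B2OC(C)(C)C(C)(C)O2)cc1Br
F2 | step 12 | 3-bromo-4-methoxy-5-methylphenol | COc1c(C)cc(O)cc1Br
F3 | step 12 | (3-bromo-4-methoxy-5-methylphenoxy)(tert-butyl)dimethylsilane | COc1c(C)cc(O[Si](C)(C)C(C)(C)C)cc1Br
F4 | step 12 | [5-(tert-butyldimethylsilyloxy)-2-methoxy-3-methylphenyl]magnesium bromide | COc1c(C)cc(O[Si](C)(C)C(C)(C)C)cc1[Mg]Br
F5 | step 12 | (E)-4-[5-(tert-butyldimethylsilyloxy)-2-methoxy-3-methylphenyl]-2-methylbut-2-en-1-ol | COc1c(C)cc(O[Si](C)(C)C(C)(C)C)cc1C/C=C(\C)CO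
F6 | step 12 | (E)-4-[5-(tert-butyldimethylsilyloxy)-2-methoxy-3-methylphenyl]-2-methylbut-2-en-1-yl methanesulfonate | COc1c(C)cc(O[Si](C)(C)C(C)(C)C)cc1C/C=C(\C)COS(C)(=O)=O
F7 | step 12 | tert-butyl{3-[(E)-4-chloro-3-methylbut-2-en-1-yl]-4-methoxy-5-methylphenoxy}dimethylsilane | COc1c(C)cc(O[Si](C)(C)C(C)(C)C)cc1C/C=C(\C)CCl
F8 | step 12 | {(E)-4-[5-(tert-butyldimethylsilyloxy)-2-methoxy-3-methylphenyl]-2-methylbut-2-en-1-yl}barium chloride | COc1c(C)cc(O[Si](C)(C)C(C)(C)C)cc1C/C=C(\C)C[Ba]Cl
F9 | step 12 | (2Z,6E)-8-[5-(tert-butyldimethylsilyloxy)-2-methoxy-3-methylphenyl]-2-iodo-6-methylocta-2,6-dien-4-ol | COc1c(C)cc(O[Si](C)(C)C(C)(C)C)cc1C/C=C(\C)CC(O)/C=C(/C)I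
F10 | step 12 | (2R,6Z,10E)-12-[5-(tert-butyldimethylsilyloxy)-2-methoxy-3-methylphenyl]-8-hydroxy-N-methoxy-N,2,6,10-tetramethyldodeca-6,10-dienamide | COc1c(C)cc(O[Si](C)(C)C(C)(C)C)cc1C/C=C(\C)CC(O)/C=C(/C)CCC[C@@H](C)C(=O)N(C)OC
F11 | step 12 | (2E,6Z,11R,13E)-1-[5-(tert-butyldimethylsilyloxy)-2-methoxy-3-methylphenyl]-5,15-dihydroxy-3,7,11,15-tetramethylhexadeca-2,6,13-trien-12-one | COc1c(C)cc(O[Si](C)(C)C(C)(C)C)cc1C/C=C(\C)CC(O)/C=C(/C)CCC[C@@H](C)C(=O)/C=C/C(C)(C)O
F12 | step 12 | (2E,6Z,11R,13E)-1-[5-(tert-butyldimethylsilyloxy)-2-methoxy-3-methylphenyl]-15-hydroxy-3,7,11,15-tetramethylhexadeca-2,6,13-triene-5,12-dione | COc1c(C)cc(O[Si](C)(C)C(C)(C)C)cc1C/C=C(\C)CC(=O)/C=C(/C)CCC[C@@H](C)C(=O)/C=C/C(C)(C)O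
F13 | step 5 | (2R,6Z)-8-hydroxy-N-methoxy-N,2,6-trimethyloct-6-enamide | OC/C=C(/C)CCC[C@@H](C)C(=O)N(C)OC
F14 | step 5 | (2R,6Z)-N-methoxy-N,2,6-trimethyl-8-oxooct-6-enamide | O=C/C=C(/C)CCC[C@@H](C)C(=O)N(C)OC
F15 | step 10 | lithium 4-lithio-2-methylbut-3-yn-2-olate | [Li]C#CC(C)(C)O[Li]
F16 | step 10 | (2E,6Z,11R)-5,15-dihydroxy-1-(2-methoxy-3-methylphenyl)-3,7,11,15-tetramethylhexadeca-2,6-dien-13-yn-12-one | COc1c(C)cccc1C/C=C(\C)CC(O)/C=C(/C)CCC[C@@H](C)C(=O)C#CC(C)(C)O
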